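At the reading, 8.0 h after mixing, the target in each flask depends on how long the catalyst has stood free.

common to all: starting material 0.098 M; second substrate 0.0980 M; free catalyst 0.98 mM; added ligand 1.3 mM; time 8.0 h
- gamma: temperature 10 °C
- alpha: temperature 55 °C
- theta: temperature 25 °C
- delta: temperature 40 °C

    free catalyst + added ligand ⇌ idle complex (K1 = 1100 M⁻¹, k1 = 160 M⁻¹ h⁻¹, Ea1 = 55.0 kJ mol⁻¹, ΔH1 = −2.00 kJ mol⁻¹)
    target + free catalyst ⇌ isomer of the product + free catalyst, rate k2*[free catalyst]*[target] forward; the back reaction follows from the equilibrium constant (K2 = 2.7, k2 = 57 M⁻¹ h⁻¹, Ea2 = 71.0 kJ mol⁻¹, ΔH2 = −16.0 kJ mol⁻¹)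
    second substrate + free catalyst ⇌ catalyst intermediate B (K3 = 1700 M⁻¹, k3 = 890 M⁻¹ h⁻¹, Ea3 = 62.0 kJ mol⁻¹, ΔH3 = 0 kJ mol⁻¹)
    starting material + free catalyst ⇌ catalyst intermediate A (K4 = 18 M⁻¹, k4 = 180 M⁻¹ h⁻¹, Ea4 = 44.0 kJ mol⁻¹, ΔH4 = −31.0 kJ mol⁻¹)
    catalyst intermediate A → free catalyst + target (k5 = 8.8 h⁻¹, Ea5 = 81.0 kJ mol⁻¹)
    catalyst intermediate B → free catalyst + second product (k6 = 31 h⁻¹, Ea6 = 81.0 kJ mol⁻¹)
    (constants at 25 °C)

* the flask that comes out highest in amount of target, in percent of the starting material charged, or "all alike" when all lie within 1.5 percentage points (gamma / alpha / theta / delta / all alike)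
* target at the end, in percent of the starting material charged, gamma
* target at the end, in percent of the starting material charged, alpha
* target at the end, in percent of the starting material charged, theta
* target at the end, in percent of the starting material charged, delta

- the constants hold at 25 °C; other temperatures follow from the activation energies and enthalpies

Capture of starting material and isomerisation of target both run on free catalyst, so one clock serves both. The starting material obeys a pseudo-first-order law in that clock. Its constant r is the capture rate with the whole catalyst charge free, multiplied by the chance that catalyst intermediate A goes on to target and does not fall back.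

The catalyst's time is then shared out. Per free catalyst, catalyst intermediate A holds a seat s and the idle complex a seat l. The added ligand is taken as its charge less 0.5 of the catalyst charge, so l = 0.891. Catalyst intermediate B falls back far more slowly than it breaks down, so its seat at full charge is b, and consuming the whole charge costs w hours.

Two lower bounds follow, and the larger is taken:

t / (1 + s + b + l), or (t − w) / (1 + s + l)

For alpha:

r = 0.468 h⁻¹, s = 0.268, b = 1.40, w = 0.163 h

The second bound is the larger in alpha. This gives alpha's free hours, the time integral of free catalyst as a fraction of its charge: 3.63 h.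

The curve of target in alpha starts with a slope of 0.175 h⁻¹ of the charge, taken before any idle complex has formed. Isomerisation runs alongside capture on the same clock, relaxing in alpha at 1.28 h⁻¹, faster than r, so the curve has no sharp knee: it bends gradually below the converted fraction, 1 − exp(−rH), towards the isomerisation equilibrium share of target, c = 1 / (1 + K), with K taken at the flask's temperature. Target is estimated as the lower of the two, which is an estimate and not a bound:

alpha: converted 81.7%, level 40.1%, target 40.1%

delta: r = 0.205 h⁻¹, H = 3.08 h, converted 46.8%, level 33.5%, target 33.5%

theta: r = 0.0826 h⁻¹, H = 1.69 h, converted 13.0%, level 27.0%, target 13.0%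

gamma: r = 0.0301 h⁻¹, H = 0.995 h, converted 2.95%, level 20.8%, target 2.95%

The reckoning ranks alpha highest.

The forecast also names alpha, with 3.4% for gamma, 38% for alpha, 14.5% for theta and 34% for delta, and holds that “alpha only narrowly beats delta”. Its figure for theta is higher than the converted fraction reckoned here, and its figure for alpha is lower than the level reckoned here.

In the simulation alpha comes highest at 39.0%, with delta at 35.9%, theta at 15.7% and gamma at 3.43%. In alpha the breakdown of catalyst intermediate B had 96% of its turnover behind it after 0.800 h, while capture of starting material, with 37% behind it after 1.60 h, ran on to the end. The free hours 3.63 h leave 18.3% of the starting material in alpha, where 15% stood unbound. A neighbour like alpha but charged with 2.4 × 10⁻⁴ M of free catalyst is reckoned at 2.86 h of free time, which leaves 72.1% of its starting material, and that flask held 69.5% at 8.00 h.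

The numbers are invented, and the outcome is calculated.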